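(The data come from a simulation from invented constants; noise was put on by code.)

Watch [J] against the L charged: in the birch run it levels off at 88.8% of the charge, less than the charge, although solid L reads 0% as early as 0.625 d.

| flask | L | D | remark | time |
|---|---|---|---|---|
| birch | 0.25 M | 1 M | run made earlier |  |
| south-west | 0.25 M | 0.700 M |  | 8.0 d |
| west | 0.50 M | 0.700 M |  | 8.0 d |
| north-west | 1.0 M | 0.700 M |  | 8.0 d |

- birch (time / d: J / %, L / %): 0.625: 65.7, 0; 1.67: 87.8, 0; 3.00: 88.5, 0; 5.00: 88.8, 0

(scatter of a reading: 0.3 percentage points)

* [J] at the end for south-west, west, north-west, in this order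
* the shape of the row from first to last (falls, then rises / rises, then falls / rises all the way / hardly changes / falls all the way)

- L is a solid; its amount is given per volume of the solution
- at the start none of L is in solution
- "hardly changes" means that all values lie within two and a half points (for a concentration: within two and a half percent of the largest)

Keep the books on L, the limiting reagent of the birch run, where its 0.25 M is less than the 1 M of D. The first entry is solid L, 0% at 5.00 d. The second is J, 0.222 M. At 0.625 d a gap of 34.3% stands unread and later shrinks, so take it as dissolved L, called Z, which D turns into J. The 11.2% that stays unread needs a sink, so assume that Z also adds to J and gives X, which holds two L and one D. That third entry, 0.0140 M of X, closes the books on L. Each J and each X took one D, so the birch run ends with a fraction x = 76.4% of its D.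

Z now has two routes, and the route to X runs against the route to J as σ[J]/[D]. Following [J] as D is used gives [J]/[D]₀ = (x^σ − x)/(1 − σ), where [D]₀ is the charged D. The birch books then give the reading σ = 0.438, the side ratio, which is the rate constant of the route to X over that of the route to J, a selectivity factor.

[J] grows while [D] > σ[J], and the two balance at x = 23.0%, with [J] = 0.368 M. The books put this balance at a charge of 0.710 M of L, more than the 0.50 M of west and less than the 1.0 M of north-west. My reckoning is therefore a row that rises, then falls.

The forecast differs: 0.155 M, 0.155 M, 0.155 M, hardly changes. In its words, “The row is flat.”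

The flasks give 0.208 M, 0.330 M and 0.298 M: rises, then falls, turning at 0.71 M.

    Z + D → J (k = 5.01 × 10⁻⁵ L mol⁻¹ s⁻¹)
    L ⇌ Z, rate k2*(cs2 - [Z]) while solid is left; crystals form when [Z] > cs2 (solubility = 0.360 M, k = 1.79 × 10⁻⁵ s⁻¹)
    Z + J → X (k = 2.29 × 10⁻⁵ L mol⁻¹ s⁻¹)

In south-west at 0.262 d, Z is used by the route to J 37 times as fast as by the route to X. Through σ, the same comparison [D]/(σ[J]) at 8.00 d reads 1.97 in west, more than one, and 0.401 in north-west, less than one, where [D] stands at 0.0523 M.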